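**Retrosynthetic overview**

1. Target 16 ⇒ Mitsunobu O-alkylation of 4-hydroxy-5-methylcoumarin 4 (lactone ring closed first, separately, from 1 + 2) with the primary allylic alcohol of diol 15.
2. 15 ⇒ ester reduction of 14; 14 ⇒ catalyst-controlled CBS reduction of racemic methylenecyclohexanone 13, run as a kinetic resolution that fixes both stereocentres.
3. 13 ⇒ decarboxylation of 12 ⇒ key step: oxidative 6-endo radical closure of acyclic β-keto ester 11. The keto-ester α-carbon reacts with reversed polarity (electrophilic α-carbonyl radical) at the isopropenyl CH2, closing the CH2–CH2 ring bond, not the bond at the quaternary carbon.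
4. 11 ⇒ Roskamp homologation of aldehyde 9 ⇒ Claisen rearrangement of 8-hydroxygeranate 6 with isobutyraldehyde 7 (sets the gem-dimethyl carbon, the chain-bearing CH and the future exocyclic methylene).
5. 6 ⇒ allylic oxidation of methyl geranate 5. Ring order: coumarin lactone (step 1), then the single carbocycle (step 5).

Assumption: methyl geranate 5 is bought as the pure 2E ester; locants C1/C3 in the Why lines are the cyclohexyl locants of 13 and 14 (C1 carries the side chain, C3 the oxygen).

**Step 1**
Reactants: 1 2'-hydroxy-6'-methylacetophenone; 2 diethyl carbonate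
Product: 4 4-hydroxy-5-methylcoumarin, via keto ester 3 (not isolated)
Conditions: NaH (3 equiv), toluene, 110 °C; then aq. HCl
Reagents that add atoms: none
Why: Claisen-type C-acylation of the methyl ketone enolate by diethyl carbonate, then lactonisation of the phenoxide onto the new ester, is the standard entry to 4-hydroxycoumarins; no stereocentre.

**Step 2**
Reactants: 5 methyl (2E)-geranate
Product: 6 methyl (2E,6E)-8-hydroxy-3,7-dimethylocta-2,6-dienoate
Conditions: SeO2 (0.3 equiv), t-BuOOH (3 equiv), salicylic acid (0.1 equiv), CH2Cl2, rt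
Reagents that add atoms: tert-butyl hydroperoxide, CC(C)(C)OO (stoichiometric source of the new oxygen, passed on through catalytic selenium dioxide, O=[Se]=O)
Why: SeO2/t-BuOOH allylic oxidation (ene reaction then [2,3]-shift) hydroxylates only the E-methyl of the electron-rich terminal alkene and leaves the conjugated 2,3-alkene alone; no stereocentre.

**Step 3**
Reactants: 6 methyl (2E,6E)-8-hydroxy-3,7-dimethylocta-2,6-dienoate; 7 isobutyraldehyde
Product: 9 racemic methyl (2E)-3,7,7-trimethyl-8-oxo-6-(prop-1-en-2-yl)oct-2-enoate, via allyl isobutenyl ether 8 (not isolated)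
Conditions: 7 (5 equiv), p-TsOH·H2O (2 mol %), p-cymene, Dean–Stark, 110 to 175 °C
Reagents that add atoms: none
Why: Acid-catalysed acetalisation/elimination gives the allyl isobutenyl ether, whose Claisen rearrangement joins the future gem-dimethyl carbon to the chain-bearing CH and delivers the isopropenyl group and a non-enolisable aldehyde; the new CH stereocentre forms as a racemate and is resolved in step 7.

**Step 4**
Reactants: 9 racemic aldehyde; 10 ethyl diazoacetate
Product: 11 racemic 1-ethyl 10-methyl (8E)-4,4,8-trimethyl-3-oxo-5-(prop-1-en-2-yl)dec-8-enedioate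
Conditions: SnCl2 (10 mol %), CH2Cl2, rt
Reagents that add atoms: none
Why: Roskamp reaction — SnCl2-catalysed addition of the diazo ester to the aldehyde with 1,2-hydride shift and loss of N2 gives the β-keto ester, the enoate and alkenes being inert; no new stereocentre.

**Step 5**
Reactants: 11 racemic acyclic β-keto ester
Product: 12 racemic ethyl 4-[(3E)-5-methoxy-3-methyl-5-oxopent-3-en-1-yl]-3,3-dimethyl-5-methylidene-2-oxocyclohexane-1-carboxylate
Conditions: Mn(OAc)3·2H2O (2.0 equiv), Cu(OAc)2·H2O (1.0 equiv, turned over by the manganese salt), degassed AcOH, 25 °C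
Reagents that add atoms: none
Why: Oxidative free-radical cyclisation — the trivalent manganese enolate gives an electrophilic α-keto-ester radical (an enolonium equivalent of the normally nucleophilic α-carbon) that adds 6-endo to the nucleophilic terminal CH2 of the isopropenyl group, and divalent copper acetate oxidises the resulting tertiary radical with loss of a methyl hydrogen to the exocyclic alkene; the gem-dimethyl carbon blocks aromatisation, the electron-poor enoate does not trap the radical, and the only new stereocentre (ester carbon) is erased in step 6.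

**Step 6**
Reactants: 12 racemic cyclic β-keto ester
Product: 13 racemic methyl (2E)-5-(2,2-dimethyl-6-methylidene-3-oxocyclohexyl)-3-methylpent-2-enoate
Conditions: LiCl (3 equiv), H2O (2 equiv), DMSO, 140 °C
Reagents that add atoms: none
Why: Krapcho dealkoxycarbonylation removes only the β-keto ester carboxylate; the unactivated methyl enoate survives and the non-conjugated exocyclic alkene does not migrate.

**Step 7**
Reactants: 13 racemic ketone
Product: 14 methyl (2E)-5-[(1R,3S)-3-hydroxy-2,2-dimethyl-6-methylidenecyclohexyl]-3-methylpent-2-enoate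
Conditions: (R)-2-methyl-CBS-oxazaborolidine (0.2 equiv), catecholborane (0.55 equiv), toluene, −78 to −40 °C, to about 50 % conversion; silica chromatography removes unreacted (1S)-13
Reagents that add atoms: none
Why: Corey–Bakshi–Shibata reduction run as a kinetic resolution — the (R)-catalyst delivers hydride to the face that gives the S carbinol, which for the 1R ketone is also the substrate-preferred axial attack (equatorial OH cis to the equatorial side chain), so that enantiomer is reduced fast to the (1R,3S) alcohol while the 1S ketone is left behind; catecholborane at low temperature does not hydroborate the alkenes.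

**Step 8**
Reactants: 14 (1R,3S) hydroxy ester
Product: 15 (2E)-5-[(1R,3S)-3-hydroxy-2,2-dimethyl-6-methylidenecyclohexyl]-3-methylpent-2-en-1-ol
Conditions: i-Bu2AlH (3.5 equiv), CH2Cl2, −78 °C; aq. potassium sodium tartrate (KNaC4H4O6)
Reagents that add atoms: none
Why: i-Bu2AlH 1,2-reduction of the α,β-unsaturated ester gives the E-allylic alcohol without conjugate reduction; isolated alkenes and stereocentres are untouched.

**Step 9**
Reactants: 15 diol; 4 4-hydroxy-5-methylcoumarin
Product: 16 4-{[(2E)-5-[(1R,3S)-3-hydroxy-2,2-dimethyl-6-methylidenecyclohexyl]-3-methylpent-2-en-1-yl]oxy}-5-methyl-2H-chromen-2-one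
Conditions: PPh3, DIAD, THF, 0 °C to rt
Reagents that add atoms: none
Why: Mitsunobu etherification — the acidic 4-hydroxycoumarin (pKa about 4) is alkylated on O4 by the activated primary allylic alcohol in an SN2 step without allylic transposition, while the hindered neopentyl-type secondary alcohol does not react; stereocentres untouched.

**Compound list**

1 | 1-(2-hydroxy-6-methylphenyl)ethan-1-one (2'-hydroxy-6'-methylacetophenone) | CC(=O)c1c(C)cccc1O | starting material
2 | diethyl carbonate | CCOC(=O)OCC | starting material
3 | ethyl 3-(2-hydroxy-6-methylphenyl)-3-oxopropanoate | CCOC(=O)CC(=O)c1c(C)cccc1O | intermediate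
4 | 4-hydroxy-5-methyl-2H-chromen-2-one (4-hydroxy-5-methylcoumarin) | Cc1cccc2oc(=O)cc(O)c12 | intermediate
5 | methyl (2E)-3,7-dimethylocta-2,6-dienoate (methyl geranate) | CC(C)=CCC/C(C)=C/C(=O)OC | starting material
6 | methyl (2E,6E)-8-hydroxy-3,7-dimethylocta-2,6-dienoate | OC/C(C)=C/CC/C(C)=C/C(=O)OC | intermediate
7 | 2-methylpropanal (isobutyraldehyde) | CC(C)C=O | starting material
8 | methyl (2E,6E)-3,7-dimethyl-8-[(2-methylprop-1-en-1-yl)oxy]octa-2,6-dienoate | CC(C)=COC/C(C)=C/CC/C(C)=C/C(=O)OC | intermediate
9 | methyl (2E)-3,7,7-trimethyl-8-oxo-6-(prop-1-en-2-yl)oct-2-enoate, racemic | C=C(C)C(CC/C(C)=C/C(=O)OC)C(C)(C)C=O | intermediate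
10 | ethyl diazoacetate | CCOC(=O)C=[N+]=[N-] | starting material
11 | 1-ethyl 10-methyl (8E)-4,4,8-trimethyl-3-oxo-5-(prop-1-en-2-yl)dec-8-enedioate, racemic | CCOC(=O)CC(=O)C(C)(C)C(CC/C(C)=C/C(=O)OC)C(C)=C | intermediate
12 | ethyl 4-[(3E)-5-methoxy-3-methyl-5-oxopent-3-en-1-yl]-3,3-dimethyl-5-methylidene-2-oxocyclohexane-1-carboxylate, racemic, epimers at the ester carbon | CCOC(=O)C1CC(=C)C(CC/C(C)=C/C(=O)OC)C(C)(C)C1=O | intermediate
13 | methyl (2E)-5-(2,2-dimethyl-6-methylidene-3-oxocyclohexyl)-3-methylpent-2-enoate, racemic | C=C1CCC(=O)C(C)(C)C1CC/C(C)=C/C(=O)OC | intermediate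
14 | methyl (2E)-5-[(1R,3S)-3-hydroxy-2,2-dimethyl-6-methylidenecyclohexyl]-3-methylpent-2-enoate | C=C1CC[C@H](O)C(C)(C)[C@@H]1CC/C(C)=C/C(=O)OC | intermediate
15 | (2E)-5-[(1R,3S)-3-hydroxy-2,2-dimethyl-6-methylidenecyclohexyl]-3-methylpent-2-en-1-ol | C=C1CC[C@H](O)C(C)(C)[C@@H]1CC/C(C)=C/CO | intermediate
16 | 4-{[(2E)-5-[(1R,3S)-3-hydroxy-2,2-dimethyl-6-methylidenecyclohexyl]-3-methylpent-2-en-1-yl]oxy}-5-methyl-2H-chromen-2-one | C=C1CC[C@H](O)C(C)(C)[C@@H]1CC/C(C)=C/COc1cc(=O)oc2cccc(C)c12 | target

**Totals**

Total step count: 9 (step 1 makes the coumarin; steps 2 to 9 are the terpenoid line).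
Longest linear sequence: 8 steps (5 to 16).

**Three steps most likely to fail**

Step 3. At 175 °C with acid the 2-methylallylic alcohol 6 may ionise or transpose before it is vinylated. The fallback sets out again from 6 and makes the same ether under base by copper-catalysed O-vinylation with 1-iodo-2-methylprop-1-ene (CuI (copper monoiodide), 3,4,7,8-tetramethyl-1,10-phenanthroline, Cs2CO3, toluene, 120 °C). Ether 8 then rearranges in the same pot and the route is rejoined at aldehyde 9. New compounds: none F0.

Step 5. Product 12 still carries an enolisable hydrogen between its two carbonyls and can be oxidised a second time by the manganese salt; the copper salt may also give some endocyclic alkene. The fallback sets out from 11. The active methylene is chlorinated (NCS, CH2Cl2) to the α-chloro keto diester F1. This is cyclised with the same Mn(OAc)3/Cu(OAc)2 couple (AcOH, 50 °C) to the chloro cyclohexanone ester F2, which has no enolisable hydrogen left and cannot be over-oxidised. Zn/AcOH then removes the chlorine and the route is rejoined at 12.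

Step 7. The selectivity factor of the kinetic resolution may be too low for high ee, and at best half of 13 is used. The fallback sets out from 13. NaBH4 (MeOH, 0 °C, axial attack) gives the racemic cis hydroxy ester F3. This is esterified with (S)-2-methoxy-2-phenylacetic acid (DCC, DMAP, CH2Cl2) and the two diastereomeric esters are separated on silica. The (1R,3S) O-methylmandelate ester F4 is cleaved with K2CO3/MeOH and the route is rejoined at 14.

**Further compounds**

F0 | step 3 | none | none
F1 | step 5 | 1-ethyl 10-methyl (8E)-2-chloro-4,4,8-trimethyl-3-oxo-5-(prop-1-en-2-yl)dec-8-enedioate | CCOC(=O)C(Cl)C(=O)C(C)(C)C(CC/C(C)=C/C(=O)OC)C(C)=C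
F2 | step 5 | ethyl 1-chloro-4-[(3E)-5-methoxy-3-methyl-5-oxopent-3-en-1-yl]-3,3-dimethyl-5-methylidene-2-oxocyclohexane-1-carboxylate | CCOC(=O)C1(Cl)CC(=C)C(CC/C(C)=C/C(=O)OC)C(C)(C)C1=O
F3 | step 7 | racemic methyl (2E)-5-[(1RS,3SR)-3-hydroxy-2,2-dimethyl-6-methylidenecyclohexyl]-3-methylpent-2-enoate | C=C1CC[C@H](O)C(C)(C)[C@@H]1CC/C(C)=C/C(=O)OC.C=C1CC[C@@H](O)C(C)(C)[C@H]1CC/C(C)=C/C(=O)OC
F4 | step 7 | methyl (2E)-5-[(1R,3S)-3-{[(2S)-2-methoxy-2-phenylacetyl]oxy}-2,2-dimethyl-6-methylidenecyclohexyl]-3-methylpent-2-enoate | C=C1CC[C@H](OC(=O)[C@@H](OC)c2ccccc2)C(C)(C)[C@@H]1CC/C(C)=C/C(=O)OC
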